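Per mole per litre of X charged, ask how far L has got by a given time; that measure carries these flasks.

| flask | L | X | remark | time |
|---|---|---|---|---|
| maple | 0.25 M | 0.38 M | run made earlier |  |
| alder | 0.25 M | 0.76 M | run made earlier |  |
| spring | 0.25 M | 0.450 M |  | 4.0 min |
| dawn | 0.25 M | 0.680 M |  | 4.0 min |
| dusk | 0.25 M | 1.00 M |  | 4.0 min |

- maple (time / min: L / %, E / %): 0.200: 95.2, 4.6; 0.500: 88.2, 11.9; 1.00: 79.2, 19.9; 1.50: 72.8, 27.0; 2.00: 66.7, 32.7; 3.00: 60.7, 39.1
- alder (time / min: L / %, E / %): 0.250: 88.6, 11.1; 0.333: 84.0, 15.5; 0.667: 72.7, 27.4; 1.00: 63.8, 35.4; 1.50: 55.0, 45.5; 3.00: 37.0, 63.3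

(standard deviation of a reading: 0.5 percentage points)



- part of the L that has reacted at the end, spring
- part of the L that has reacted at the end, dawn
- part of the L that has reacted at the end, dusk
- what raising the concentration of X from its lowest to its highest value here does to the part of the L that has reacted (changes below 5 percentage points count as none) (it rises / no change / it falls)

Begin with the two earlier runs. L and E add up to about the charge at each reading, so read L as what has not yet reacted. Take the logarithm of charged L over remaining L, as in a pseudo-first-order plot, and divide it by the charged cX. The maple run gives 1.31 M⁻¹ at 3.00 min; call this quantity, at a stated time, the reach.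

The alder run has twice the X, yet at that time its reach is 1.31 M⁻¹. So treat the reach as a function of time, the same for both charges. But it slows: the maple run gives 1.07 M⁻¹ at 2.00 min, so the last minute added 0.248 M⁻¹. Assume that the next minute adds as much, which is a bold step, and the reach at 4.0 min is 1.56 M⁻¹.

Now multiply it by each cX and undo the logarithm. My reckoning gives 50.5% for spring, 65.4% for dawn and 79.0% for dusk.

The forecast gave 47%, 61% and 74%, each lower than mine , and for the trend said it rises, in the words “Conversion rises with X”.

The flasks give 50.6%, 65.5% and 78.6%, so it rises, by 28 percentage points.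

    2 X → D (k = 0.00180 M⁻¹ s⁻¹)
    L + X → G + E (k = 0.0120 M⁻¹ s⁻¹)
    X + G ⇌ J, settled at all times (K = 5600 M⁻¹)
    Z ⇌ G, rate k4*(cs4 - [G]) while solid is left; crystals form when [G] > cs4 (solubility = 0.0990 M, k = 0.170 s⁻¹)

Turn the results back into reach: spring gives 1.57 M⁻¹ and dusk 1.54 M⁻¹. The difference in cX is the main reason that dusk stands at 78.6% and not at 50.6%. Now take the flask like dusk but with 1.7 M of X: the reach of 1.56 M⁻¹ gives 92.9%, and that flask stands at 91.6%.

The readings were generated by integration with made-up constants, and the scatter is random.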